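**Assumption (remark on the chemistry):** Marchantin C has no stereogenic centre and its 18-membered ring is conformationally mobile, so the target is achiral and "single enantiomer" needs no stereocontrol. The only stereocentre of the route (in transient 11) is formed racemic and erased in the same flask.

## Structural features

Marchantin C (14) is built from four benzene rings. Ring A is 1,2,4-trisubstituted (A1 OH, A2 O-aryl, A4 CH2), ring B is a 1,4-phenylene (B1 O, B4 CH2), ring C is 1,2,3-trisubstituted (C1 CH2, C2 O-aryl, C3 OH) and ring D is a 1,3-phenylene (D1 O, D3 CH2). Two diaryl ether oxygens (A2–O–B1 and C2–O–D1) and two ethano bridges (B4–CH2CH2–C1 and D3–CH2CH2–A4) join them into one 18-membered ring with no aryl–aryl bond. There is no stereocentre and no configurationally stable axis, so no stereocentres stand next to each other. The sensitive groups are the two electron-rich phenols, each ortho to an aryloxy oxygen; the diaryl ethers and benzylic CH2 groups tolerate acid, base, hydrogenation and BBr3. The real difficulty is threefold: closing the 18-membered ring, making the C2–O–D1 ether on a carbon flanked by two substituents, and telling apart the two oxygens of each catechol-type ring (A1/A2 and C2/C3). The key step exploits the A1(OH)/A2–O–B1 unit: ring A is a para-alkylphenol whose ortho carbon A2 carries the phenolic oxygen of a second para-alkylphenol (ring B), which is the constitution of an ortho C–O phenol-coupling product. The molecule is formally a cyclic dehydro-dimer of two 3,4′-dihydroxybibenzyl units. Forming the A2–O bond by oxidative dearomatisation of ring A therefore closes the macrocycle and fixes which ring A oxygen is free and which is arylated, in one operation.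

## Logic of the disconnections

Route in one sentence: a thallium(III) oxidation dearomatises the dibromophenol ring A of the open-chain bis(dihalophenol) 10, the phenol oxygen of ring B closes the 18-membered ring on it, and zinc restores the arene.

14 ⇒ 13. The O–CH3 bond on the C3 oxygen is cut. The methyl ether is there so that ring C does not offer a third oxidisable phenol in the key step. There is no skeletal gain. The forward step must cleave an aryl methyl ether without touching the diaryl ethers, which BBr3 does.

13 ⇒ 12. Three C–H bonds are traced to C–Br (A6) and C–Cl (B2, B6). These halogens are the control elements of the key step and are removed tracelessly. The forward step must hydrogenolyse two C–Cl bonds that flank the ether oxygen.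

12 ⇒ 10 (through 11), the key disconnection. The A2–O(B1) bond is cut; it is both a diaryl ether bond and a ring bond of the macrocycle. Cutting here removes the macrocycle and one of the two ethers at once and leaves a linear bis-phenol in which the A1 and A2 oxygens need no differentiation, because A2 is simply an ortho carbon of a phenol. The forward step demands that ring A and not ring B is oxidised, that oxygen attacks at ortho and not at para, and that closure is intramolecular. These are answered by Br on ring A against Cl on ring B, by the alkyl-blocked para position, by the methyl ether on ring C and by high dilution.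

10 ⇒ 9 ⇒ 7 + 8. Both ethano bridges are traced to diarylalkynes, and the B4–C(sp) bond is cut. Ring B then enters as a 4-iodophenol already carrying its chlorines, with no protecting group. The forward steps demand C–I over C–Br/C–Cl selectivity in the coupling and alkyne saturation without C–halogen hydrogenolysis.

7 ⇒ 6. The terminal alkyne carbon is removed to give a formyl group at C1. The formyl group is what activates ring C for ether formation, so one substituent serves twice. The forward step is a one-carbon homologation that must tolerate a free halophenol.

6 ⇒ 5 + 2. The A4–C(sp) bond is cut, so ring A enters as a 4-iodophenol carrying both bromines. The forward coupling must again select C–I over C–Br.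

5 ⇒ 3 + 4. The hindered C2–O(D1) bond is cut. With fluoride at C2 and the formyl group ortho to it, this bond forms by addition–elimination where steric crowding matters little, and both fragments are commercial monocyclic arenes. The forward step must displace fluoride faster than base damages the terminal alkyne.

2 ⇒ 1. The C–I bond para to OH is cut. The only free activated position of 1 is para, so the iodination has one outcome.

## Other disconnections considered

Alternative 1: the first route to come to mind. The cut is the benzylic C–C bond of the B4–C1 bridge, taken as C=C. The forward key step is a high-dilution intramolecular Wittig reaction of the phosphonium aldehyde A1 to the macrocyclic stilbene A2, followed by hydrogenation and double demethylation to 14. Both diaryl ethers must first be made in separate C–O couplings on catechol rings whose oxygens are pre-differentiated by protecting groups, and three to four functional-group steps are needed to set up the ylide and aldehyde termini. The key step then settles only the easiest bond of the ring. The chosen plan is estimated to be about three steps shorter and lets the ring closure create an ether and differentiate A1/A2.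

Alternative 2: ring contraction. The cut is the same bridge, but through a C–S–C unit. The bis(bromomethyl) compound A3 would be closed with sodium sulfide to the 19-membered thiacyclophane A4, and photolysis of A4 in a trialkyl phosphite would extrude sulfur to form the CH2–CH2 bond. Sulfide ring closure is reliable, but A3 already contains both ethers and every carbon, so nothing is gained in the ether construction. The contraction adds two steps to a direct reductive coupling of A3, and benzylic radical pairs in a flexible 19-membered ring can also disproportionate or escape to oligomers.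

Alternative 3: two-bond stitching. The cuts are both aryl–C bonds of the D3–CH2CH2–A4 bridge. The dibromide A5 would undergo a one-pot double Stille coupling with (E)-1,2-bis(tributylstannyl)ethene to the macrocyclic (E)-stilbene A6; because the C2 unit is symmetric, the two aryl bromides need not be differentiated. Both ethers still have to be made separately on protected catechols. The second, ring-closing coupling competes with stannylation of both termini and with oligomerisation, an E-alkene must be accommodated in the 18-membered ring, and hydrogenation plus double demethylation follow. It is no shorter and the key step again leaves the ether and catechol problems to earlier steps.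

Key step: step 7

## Steps

Step 1
Reactants: 1 2,6-dibromophenol
Product: 2 2,6-dibromo-4-iodophenol
Conditions: NIS (1.05 equiv), TsOH·H2O (10 mol %), MeCN, 0 °C → rt
Reagents that add atoms: N-iodosuccinimide, O=C1CCC(=O)N1I
Why: Electrophilic aromatic iodination (SEAr) with acid-activated NIS; the para position is the only free position activated by the OH group, both ortho positions being brominated, so one regioisomer should form.

Step 2
Reactants: 3 2-fluoro-3-methoxybenzaldehyde; 4 3-ethynylphenol
Product: 5 2-(3-ethynylphenoxy)-3-methoxybenzaldehyde
Conditions: K2CO3 (1.5 equiv), DMF, 90 °C, N2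
Reagents that add atoms: none
Why: Nucleophilic aromatic substitution (addition–elimination through a Meisenheimer complex); the fluoride of 3 is activated by the ortho formyl group, so the crowded position between CHO and OMe should be etherified by the phenoxide of 4 without a metal catalyst. The temperature is held at 90 °C to spare the terminal alkyne.

Step 3
Reactants: 5 2-(3-ethynylphenoxy)-3-methoxybenzaldehyde; 2 2,6-dibromo-4-iodophenol
Product: 6 2-{3-[(3,5-dibromo-4-hydroxyphenyl)ethynyl]phenoxy}-3-methoxybenzaldehyde
Conditions: PdCl2(PPh3)2 (3 mol %), CuI (5 mol %), Et3N/THF 1:1, rt, degassed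
Reagents that add atoms: none
Why: Sonogashira coupling; oxidative addition of Pd(0) into the C–I bond at room temperature should be far faster than into the two hindered, electron-rich C–Br bonds ortho to the phenol oxygen, and the aldehyde and free phenol are tolerated.

Step 4
Reactants: 6 2-{3-[(3,5-dibromo-4-hydroxyphenyl)ethynyl]phenoxy}-3-methoxybenzaldehyde
Product: 7 2,6-dibromo-4-{[3-(2-ethynyl-6-methoxyphenoxy)phenyl]ethynyl}phenol
Conditions: dimethyl (1-diazo-2-oxopropyl)phosphonate (1.5 equiv), K2CO3 (3 equiv), MeOH/THF, 0 °C → rt
Reagents that add atoms: dimethyl (1-diazo-2-oxopropyl)phosphonate (Ohira–Bestmann reagent), CC(=O)C(=[N+]=[N-])P(=O)(OC)OC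
Why: Ohira–Bestmann variant of the Seyferth–Gilbert homologation; methanolysis releases dimethyl (diazomethyl)phosphonate, which should convert the non-enolisable aryl aldehyde into the terminal alkyne through a diazoalkene and 1,2-hydride shift of the alkylidene carbene. The internal alkyne, the aryl bromides and the deprotonated phenol are inert.

Step 5
Reactants: 7 2,6-dibromo-4-{[3-(2-ethynyl-6-methoxyphenoxy)phenyl]ethynyl}phenol; 8 2,6-dichloro-4-iodophenol
Product: 9 2,6-dibromo-4-[(3-{2-[(3,5-dichloro-4-hydroxyphenyl)ethynyl]-6-methoxyphenoxy}phenyl)ethynyl]phenol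
Conditions: PdCl2(PPh3)2 (3 mol %), CuI (5 mol %), Et3N/THF 1:1, rt → 40 °C, degassed
Reagents that add atoms: none
Why: Second Sonogashira coupling, again selective for the C–I bond (of 8) over the C–Br and C–Cl bonds; all four halogens and both phenols are carried unprotected.

Step 6
Reactants: 9 2,6-dibromo-4-[(3-{2-[(3,5-dichloro-4-hydroxyphenyl)ethynyl]-6-methoxyphenoxy}phenyl)ethynyl]phenol
Product: 10 2,6-dibromo-4-[2-(3-{2-[2-(3,5-dichloro-4-hydroxyphenyl)ethyl]-6-methoxyphenoxy}phenyl)ethyl]phenol
Conditions: H2 (1 atm), 5% Pt/C, EtOAc, rt, stopped at 4 equiv H2 uptake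
Reagents that add atoms: none
Why: Heterogeneous catalytic hydrogenation of both diarylalkynes to the ethano bridges; platinum is chosen over palladium because it saturates C≡C and C=C much faster than it hydrogenolyses aryl C–Br and C–Cl bonds.

Step 7
Reactants: 10 2,6-dibromo-4-[2-(3-{2-[2-(3,5-dichloro-4-hydroxyphenyl)ethyl]-6-methoxyphenoxy}phenyl)ethyl]phenol
Product: 12 A6-bromo-B2,B6-dichloro-marchantin C C3-O-methyl ether (the macrocycle of 14 with Br on ring A ortho to OH; Cl on both ring B carbons ortho to the ether oxygen; OMe on ring C), via macrocyclic bromodienone 11 (not isolated)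
Conditions: Tl(NO3)3·3H2O (2.5 equiv), MeOH/THF 4:1, 1 mM, −20 → 0 °C; then Zn dust, AcOH, rt
Reagents that add atoms: none
Why: Thallium(III) binds the more easily oxidised 2,6-dibromophenol (ring A) as an aryloxythallium species and removes two electrons, leaving a phenoxonium-type ring A with positive character at the two bromine-bearing ortho carbons and at the alkyl-bearing para carbon. The hydroxyl oxygen of the 2,6-dichlorophenol (ring B) attacks one ortho carbon, which dearomatises ring A to the 6-aryloxy-2,6-dibromocyclohexa-2,4-dienone 11 and closes the 18-membered ring by intramolecular O–C(ortho) bond formation; the para-phenylene and two flexible ethano bridges let the termini meet without strain. Zinc in acetic acid then reduces the C–Br bond at the sp3 carbon and re-aromatises ring A, so the original phenol oxygen stays as A1-OH and the new aryloxy group sits ortho to it at A2. The closest known reaction type is the thallium(III) nitrate coupling of an o,o′-dibromophenol with an o,o′-dichlorophenol followed by zinc reduction, established for isodityrosine-type macrocyclic diaryl ethers of 14 to 17 ring atoms. The one new stereocentre, C(Br)(OAr) of 11, forms racemic and is destroyed in the reduction, so it needs no control. The step needs ring A to be oxidised and ring B to act as nucleophile, which the lower oxidation potential of the bromophenol relative to the chlorophenol is expected to secure. It needs ortho and not para attack: the para carbon carries the chain, methanol adducts formed there should be returned to the phenol by zinc, and the two ortho carbons are equivalent. It needs intramolecular reaction, which the 1 mM dilution serves, while the methyl ether on ring C removes any third oxidisable phenol and the four halogens block ortho C–C coupling on both phenols.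

Step 8
Reactants: 12 A6-bromo-B2,B6-dichloro-marchantin C C3-O-methyl ether
Product: 13 marchantin C C3-O-methyl ether (the macrocycle of 14 with OMe on ring C in place of OH)
Conditions: H2 (3 atm), 10% Pd/C, Et3N (5 equiv), MeOH/EtOAc, rt
Reagents that add atoms: none
Why: Palladium-catalysed hydrogenolysis of the aryl C–Br and C–Cl bonds with Et3N as HX acceptor; the halogens have done their work as control elements, and the diaryl ethers, phenol and methyl ether are stable.

Step 9
Reactants: 13 marchantin C C3-O-methyl ether
Product: 14 marchantin C
Conditions: BBr3 (4 equiv), CH2Cl2, −78 °C → rt; then H2O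
Reagents that add atoms: none
Why: Lewis-acid cleavage of the aryl methyl ether (O–B coordination, then SN2 attack of bromide on the methyl group); the diaryl ether C–O bonds offer no sp3 carbon for attack and should survive.

## Compound list

1 | 2,6-dibromophenol | Oc1c(Br)cccc1Br | starting material
2 | 2,6-dibromo-4-iodophenol | Oc1c(Br)cc(I)cc1Br | intermediate
3 | 2-fluoro-3-methoxybenzaldehyde | COc1cccc(C=O)c1F | starting material
4 | 3-ethynylphenol | Oc1cccc(c1)C#C | starting material
5 | 2-(3-ethynylphenoxy)-3-methoxybenzaldehyde | COc1cccc(C=O)c1Oc1cccc(c1)C#C | intermediate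
6 | 2-{3-[(3,5-dibromo-4-hydroxyphenyl)ethynyl]phenoxy}-3-methoxybenzaldehyde | COc1cccc(C=O)c1Oc1cccc(c1)C#Cc1cc(Br)c(O)c(Br)c1 | intermediate
7 | 2,6-dibromo-4-{[3-(2-ethynyl-6-methoxyphenoxy)phenyl]ethynyl}phenol | COc1cccc(C#C)c1Oc1cccc(c1)C#Cc1cc(Br)c(O)c(Br)c1 | intermediate
8 | 2,6-dichloro-4-iodophenol | Oc1c(Cl)cc(I)cc1Cl | starting material
9 | 2,6-dibromo-4-[(3-{2-[(3,5-dichloro-4-hydroxyphenyl)ethynyl]-6-methoxyphenoxy}phenyl)ethynyl]phenol | COc1cccc(C#Cc2cc(Cl)c(O)c(Cl)c2)c1Oc1cccc(c1)C#Cc1cc(Br)c(O)c(Br)c1 | intermediate
10 | 2,6-dibromo-4-[2-(3-{2-[2-(3,5-dichloro-4-hydroxyphenyl)ethyl]-6-methoxyphenoxy}phenyl)ethyl]phenol | COc1cccc(CCc2cc(Cl)c(O)c(Cl)c2)c1Oc1cccc(c1)CCc1cc(Br)c(O)c(Br)c1 | intermediate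
11 | macrocyclic bromodienone (ring A as 2,6-dibromo-6-aryloxycyclohexa-2,4-dien-1-one, the aryloxy oxygen being that of ring B; racemic) | O=C1C(Br)=CC2=CC1(Br)Oc1c(Cl)cc(cc1Cl)CCc1cccc(OC)c1Oc1cccc(c1)CC2 | intermediate (not isolated)
12 | A6-bromo-B2,B6-dichloro-marchantin C C3-O-methyl ether | Oc1c(Br)cc2cc1Oc1c(Cl)cc(cc1Cl)CCc1cccc(OC)c1Oc1cccc(c1)CC2 | intermediate
13 | marchantin C C3-O-methyl ether | Oc1ccc2cc1Oc1ccc(cc1)CCc1cccc(OC)c1Oc1cccc(c1)CC2 | intermediate
14 | marchantin C | Oc1ccc2cc1Oc1ccc(cc1)CCc1cccc(O)c1Oc1cccc(c1)CC2 | target

## Step count and least certain steps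

Total: 9 steps. Longest linear sequence: 8 steps (steps 2 to 9 from 3 and 4; step 1 is a one-step branch).

**Step 7 (key step).** Oxidation may occur in the reverse sense (ring B oxidised and attacked by the ring A oxygen), because the bromo- and chlorophenols differ only modestly in oxidation potential. The oxidised ring A may be captured at the para carbon by methanol, or by the π-system of ring D in a six-membered C–C closure, instead of by the ring B oxygen at ortho; an 18-membered closure is slow against solvent capture and small-ring closure. Intermolecular coupling to oligomers is possible if dilution is insufficient, and benzylic oxidation through a quinone methide may intervene.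
Fallback (from 7 to 14): the ring is closed by copper-catalysed cross-coupling instead of phenol oxidation. O-Methylation of 7 (MeI, K2CO3, acetone) would give 1,3-dibromo-5-{[3-(2-ethynyl-6-methoxyphenoxy)phenyl]ethynyl}-2-methoxybenzene F1. Sonogashira coupling with 4-iodophenol would give 4-{[2-(3-{[3,5-dibromo-4-methoxyphenyl]ethynyl}phenoxy)-3-methoxyphenyl]ethynyl}phenol F2, and hydrogenation over Pt/C the seco phenol 4-{2-[2-(3-{2-[3,5-dibromo-4-methoxyphenyl]ethyl}phenoxy)-3-methoxyphenyl]ethyl}phenol F3. Intramolecular Ullmann etherification (CuI, N,N-dimethylglycine, Cs2CO3, dioxane, 100 °C, 2 mM) of the ring B phenol onto one of the two equivalent C–Br bonds of ring A would close the ring to A6-bromo-marchantin C dimethyl ether F4. Hydrogenolysis (H2, Pd/C, Et3N) would give marchantin C dimethyl ether F5, and BBr3 would cleave both methyl ethers to rejoin the route at 14.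

**Step 6.** Hydrogenolysis of the C–Br bonds may accompany alkyne saturation, or reduction may stall at the stilbene stage; the key step needs both bromines on ring A intact.
Fallback (from 5 to 10): bromine is introduced only after all palladium and hydrogenation steps. Sonogashira coupling of 5 with 4-iodophenol would give 2-{3-[(4-hydroxyphenyl)ethynyl]phenoxy}-3-methoxybenzaldehyde F6. Ohira–Bestmann homologation would give 4-{[3-(2-ethynyl-6-methoxyphenoxy)phenyl]ethynyl}phenol F7, and Sonogashira coupling with 8 would give 2,6-dichloro-4-{[2-(3-[(4-hydroxyphenyl)ethynyl]phenoxy)-3-methoxyphenyl]ethynyl}phenol F8. Hydrogenation over Pt/C, with only C–Cl bonds present, would give 2,6-dichloro-4-{2-[2-(3-[2-(4-hydroxyphenyl)ethyl]phenoxy)-3-methoxyphenyl]ethyl}phenol F9. Ortho,ortho-dibromination of the ring A phenol (Br2 2.0 equiv, t-BuNH2, toluene, −40 °C), with ring B blocked by its chlorines, would then give 10.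

**Step 2.** Base-induced addition of phenoxide across the terminal alkyne, or alkyne oligomerisation, may compete with fluoride displacement at a position flanked by OMe and CHO, since both need heat and carbonate.
Fallback (from 3 to 5): the alkyne is installed after the ether. SNAr of 3 with 3-iodophenol (K2CO3, DMF, 110 °C) would give 2-(3-iodophenoxy)-3-methoxybenzaldehyde F10. Sonogashira coupling with ethynyltrimethylsilane would give 3-methoxy-2-{3-[(trimethylsilyl)ethynyl]phenoxy}benzaldehyde F11, and desilylation (K2CO3, MeOH, rt) would give 5.

**Step 8.** Hydrodechlorination may stall after loss of bromine, because the two C–Cl bonds flank the diaryl ether oxygen inside the macrocycle and liberated halide slows the catalyst.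
Fallback (from 12 to 14): the order is inverted and the reduction type changed. BBr3 demethylation of 12 would give A6-bromo-B2,B6-dichloro-marchantin C F12, whose halophenoxide form is water-soluble. Nickel–aluminium alloy in aqueous NaOH would then remove all three halogens to give 14.

## Further compounds

F1 | step 7 | 1,3-dibromo-5-{[3-(2-ethynyl-6-methoxyphenoxy)phenyl]ethynyl}-2-methoxybenzene | COc1cccc(C#C)c1Oc1cccc(c1)C#Cc1cc(Br)c(OC)c(Br)c1
F2 | step 7 | 4-{[2-(3-{[3,5-dibromo-4-methoxyphenyl]ethynyl}phenoxy)-3-methoxyphenyl]ethynyl}phenol | COc1cccc(C#Cc2ccc(O)cc2)c1Oc1cccc(c1)C#Cc1cc(Br)c(OC)c(Br)c1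
F3 | step 7 | 4-{2-[2-(3-{2-[3,5-dibromo-4-methoxyphenyl]ethyl}phenoxy)-3-methoxyphenyl]ethyl}phenol | COc1cccc(CCc2ccc(O)cc2)c1Oc1cccc(c1)CCc1cc(Br)c(OC)c(Br)c1
F4 | step 7 | A6-bromo-marchantin C dimethyl ether (OMe on rings A and C, Br on ring A ortho to OMe) | COc1c(Br)cc2cc1Oc1ccc(cc1)CCc1cccc(OC)c1Oc1cccc(c1)CC2
F5 | step 7 | marchantin C dimethyl ether (OMe on rings A and C) | COc1ccc2cc1Oc1ccc(cc1)CCc1cccc(OC)c1Oc1cccc(c1)CC2
F6 | step 6 | 2-{3-[(4-hydroxyphenyl)ethynyl]phenoxy}-3-methoxybenzaldehyde | COc1cccc(C=O)c1Oc1cccc(c1)C#Cc1ccc(O)cc1
F7 | step 6 | 4-{[3-(2-ethynyl-6-methoxyphenoxy)phenyl]ethynyl}phenol | COc1cccc(C#C)c1Oc1cccc(c1)C#Cc1ccc(O)cc1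
F8 | step 6 | 2,6-dichloro-4-{[2-(3-[(4-hydroxyphenyl)ethynyl]phenoxy)-3-methoxyphenyl]ethynyl}phenol | COc1cccc(C#Cc2cc(Cl)c(O)c(Cl)c2)c1Oc1cccc(c1)C#Cc1ccc(O)cc1
F9 | step 6 | 2,6-dichloro-4-{2-[2-(3-[2-(4-hydroxyphenyl)ethyl]phenoxy)-3-methoxyphenyl]ethyl}phenol | COc1cccc(CCc2cc(Cl)c(O)c(Cl)c2)c1Oc1cccc(c1)CCc1ccc(O)cc1
F10 | step 2 | 2-(3-iodophenoxy)-3-methoxybenzaldehyde | COc1cccc(C=O)c1Oc1cccc(I)c1
F11 | step 2 | 3-methoxy-2-{3-[(trimethylsilyl)ethynyl]phenoxy}benzaldehyde | COc1cccc(C=O)c1Oc1cccc(c1)C#C[Si](C)(C)C
F12 | step 8 | A6-bromo-B2,B6-dichloro-marchantin C | Oc1c(Br)cc2cc1Oc1c(Cl)cc(cc1Cl)CCc1cccc(O)c1Oc1cccc(c1)CC2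
A1 | alternative 1 | {4-[5-(2-{3-[2-formyl-6-methoxyphenoxy]phenyl}ethyl)-2-methoxyphenoxy]benzyl}triphenylphosphonium bromide | COc1ccc(CCc2cccc(Oc3c(C=O)cccc3OC)c2)cc1Oc1ccc(C[P+](c2ccccc2)(c2ccccc2)c2ccccc2)cc1.[Br-]
A2 | alternative 1 | macrocyclic stilbene: dimethyl ether of 14 with CH=CH in place of the B4–C1 ethano bridge (Z isomer shown) | COc1ccc2cc1Oc1ccc(cc1)/C=C\c1cccc(OC)c1Oc1cccc(c1)CC2
A3 | alternative 2 | 1-(bromomethyl)-2-{3-[2-(3-[4-(bromomethyl)phenoxy]-4-methoxyphenyl)ethyl]phenoxy}-3-methoxybenzene | BrCc1ccc(cc1)Oc1cc(CCc2cccc(Oc3c(CBr)cccc3OC)c2)ccc1OC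
A4 | alternative 2 | 19-membered thiacyclophane: dimethyl ether of 14 with CH2–S–CH2 in place of the B4–C1 ethano bridge | COc1ccc2cc1Oc1ccc(cc1)CSCc1cccc(OC)c1Oc1cccc(c1)CC2
A5 | alternative 3 | 4-bromo-2-(4-{2-[2-(3-bromophenoxy)-3-methoxyphenyl]ethyl}phenoxy)-1-methoxybenzene | COc1ccc(Br)cc1Oc1ccc(CCc2cccc(OC)c2Oc2cccc(Br)c2)cc1
A6 | alternative 3 | macrocyclic (E)-stilbene: dimethyl ether of 14 with CH=CH in place of the D3–A4 ethano bridge | COc1ccc2cc1Oc1ccc(cc1)CCc1cccc(OC)c1Oc1cccc(c1)/C=C/2
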